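**Retrosynthetic overview**
1. The three angelate esters are cut last, leaving the tricyclic enone triol 26.
2. Key disconnection: the cyclobutane CH that sits between the ketone carbon, the ring-fusion cyclobutane CH and the methyl-bearing cyclobutane carbon is a one-carbon insert in a cyclopentanone C(=O)–CH bond. Taking it out (retro ring enlargement) opens the cyclobutane and contracts the cyclohexenone, giving a cis-fused cyclopentanone–cycloheptane (hydroazulenone) that carries this carbon as CHO on the methyl-bearing quaternary carbon.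
3. That carbon is 1,3 to the ketone across the five-membered ring, so as a diazo carbon it can reach the carbonyl through a norbornane-like betaine; this is what makes the key step possible.
4. The five-membered ring comes from an intramolecular Pauson–Khand reaction of a propargyl ether hung on the CH2OH arm of a cycloheptene; reductive C–O cleavage then turns the tether into the enone methyl and the formyl precursor. The cycloheptene comes from ring-closing metathesis.
5. Both quaternary centres and the anti-1,3-diol are set on an acyclic chain by tert-(hydroxy)prenylation at one end and a (Z)-γ,γ-disubstituted allylboration at the other. Ring order: seven-membered ring, then cyclopentenone (with a temporary oxane), then cyclobutane and cyclohexenone together.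

Key step: step 17

Remark: the tert-(hydroxy)prenylation is assumed to give the anti adduct (secondary OH anti to CH2OH when the chain is drawn through the vinyl group), and for both chiral catalysts the antipode meant is the one that leads to the configuration drawn.

Abbreviations: TBS = tert-butyldimethylsilyl, TBDPS = tert-butyldiphenylsilyl, PMB = 4-methoxybenzyl, pin = pinacolato, DMP = Dess–Martin periodinane, NMO = 4-methylmorpholine N-oxide.

**Step 1**
Reactants: 1 propargyl alcohol
Product: 3 (Z)-3-iodo-2-methylprop-2-en-1-ol, via alkenylmagnesium alkoxide 2 (not isolated)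
Conditions: MeMgBr (3 equiv), CuI (10 mol %), THF, −10 °C to rt; then I2, −10 °C
Reagents that add atoms: methylmagnesium bromide, C[Mg]Br; iodine, II
Why: copper-catalysed anti-carbomagnesiation of the propargylic alkoxide (Duboudin type) should give the magnesium chelate with Mg cis to CH2O, and iodinolysis with retention fixes the Z geometry.

**Step 2**
Reactants: 3 (Z)-iodo allylic alcohol
Product: 4 tert-butyl{[(Z)-3-iodo-2-methylprop-2-en-1-yl]oxy}diphenylsilane
Conditions: TBDPSCl, imidazole, CH2Cl2, rt
Reagents that add atoms: tert-butyl(chloro)diphenylsilane, CC(C)(C)[Si](Cl)(c1ccccc1)c1ccccc1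
Why: routine silylation of a primary allylic alcohol, with the alkene geometry untouched.

**Step 3**
Reactants: 4 TBDPS ether of the (Z)-iodo alcohol
Product: 6 (Z)-allylboronate tert-butyl{[(Z)-2-methyl-4-(Bpin)but-2-en-1-yl]oxy}diphenylsilane, via alkenyllithium 5 (not isolated)
Conditions: t-BuLi (2.1 equiv), Et2O, −78 °C; then ICH2Bpin, −78 °C to rt
Reagents that add atoms: 2-(iodomethyl)-4,4,5,5-tetramethyl-1,3,2-dioxaborolane, ICB1OC(C)(C)C(C)(C)O1
Why: iodine–lithium exchange with retention followed by Matteson homologation (borate formation, 1,2-shift of the alkenyl group with loss of iodide) should give the allylboronate with CH2B cis to CH2OSi.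

**Step 4**
Reactants: 7 mono-PMB ether of trimethylene glycol; 8 isoprene monoxide
Product: 9 (2R,3R)-5-[(4-methoxybenzyl)oxy]-2-methyl-2-vinylpentane-1,3-diol
Conditions: racemic epoxide in threefold excess, cyclometallated π-allyliridium C,O-benzoate complex from [Ir(cod)Cl]2, Tol-BINAP, 4-cyano-3-nitrobenzoic acid and allyl acetate (5 mol %), K3PO4 (5 mol %), THF, 45 °C
Reagents that add atoms: none
Why: redox-neutral transfer-hydrogenative carbonyl tert-(hydroxy)prenylation (Krische type), in which every atom of both partners ends up in the diol: the aldehyde formed by alcohol dehydrogenation is attacked by the (E)-σ-allyliridium species through a closed chair transition state, which sets the quaternary centre anti to the carbinol, while the chiral ligand sets the carbinol configuration.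

**Step 5**
Reactants: 9 diol
Product: 10 bis-TBS ether of 9
Conditions: TBSOTf (2.5 equiv), 2,6-lutidine, CH2Cl2, −78 to 0 °C
Reagents that add atoms: tert-butyldimethylsilyl trifluoromethanesulfonate, CC(C)(C)[Si](C)(C)OS(=O)(=O)C(F)(F)F
Why: silylation with the triflate covers the primary and the hindered neopentyl secondary hydroxyl in one operation.

**Step 6**
Reactants: 10 bis-TBS ether
Product: 11 (3R,4R)-3-(TBS-oxy)-4-(TBS-oxymethyl)-4-methylhex-5-en-1-ol
Conditions: DDQ, CH2Cl2/pH 7 buffer, 0 °C to rt
Reagents that add atoms: none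
Why: oxidative cleavage of the PMB ether is orthogonal to silyl ethers and the vinyl group.

**Step 7**
Reactants: 11 primary alcohol
Product: 12 (3R,4R)-3-(TBS-oxy)-4-(TBS-oxymethyl)-4-methylhex-5-enal
Conditions: DMP, CH2Cl2, 0 °C to rt
Reagents that add atoms: none
Why: Dess–Martin oxidation gives the β-silyloxy aldehyde without β-elimination.

**Step 8**
Reactants: 12 aldehyde; 6 (Z)-allylboronate
Product: 13 (3S,4R,6R,7R)-6-(TBS-oxy)-7-(TBS-oxymethyl)-3-(TBDPS-oxymethyl)-3,7-dimethylnona-1,8-dien-4-ol
Conditions: allylboronate in 1.5-fold excess, (S)-TRIP phosphoric acid (5 mol %), 4 Å molecular sieves, toluene, −30 °C to rt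
Reagents that add atoms: none
Why: Brønsted-acid-catalysed allylboration through a Zimmerman–Traxler chair transfers the Z geometry to the new quaternary centre (OH syn to CH2OSi, anti to CH3), and the chiral acid, reinforced by the 1,3-anti preference of the β-silyloxy aldehyde, selects the aldehyde face.

**Step 9**
Reactants: 13 homoallylic alcohol
Product: 14 TBS ether of 13 (diene with four silyl ethers)
Conditions: TBSOTf, 2,6-lutidine, CH2Cl2, 0 °C to rt
Reagents that add atoms: tert-butyldimethylsilyl trifluoromethanesulfonate, CC(C)(C)[Si](C)(C)OS(=O)(=O)C(F)(F)F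
Why: the triflate is reactive enough to silylate the secondary hydroxyl next to the quaternary carbon.

**Step 10**
Reactants: 14 diene
Product: 15 cycloheptene: 3,7-dimethylcyclohept-1-ene with 3-CH2OTBS, 4-OTBS, 6-OTBS and 7-CH2OTBDPS (3-CH2O cis to 4-O; 4-O trans to 6-O; 7-CH2O cis to 3-CH2O)
Conditions: second-generation Hoveyda–Grubbs catalyst [RuCl2(H2IMes)(=CH-C6H4-2-OiPr)] (10 mol %), toluene, 90 °C, argon sparge
Reagents that add atoms: none
Why: ring-closing metathesis of the two vinyl groups, helped by the Thorpe–Ingold effect of both quaternary carbons, should close the seven-membered ring as the cis alkene.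

**Step 11**
Reactants: 15 cycloheptene
Product: 16 primary alcohol (3-CH2OH) with the other three silyl ethers intact
Conditions: HF·pyridine, pyridine, THF, 0 °C
Reagents that add atoms: none
Why: buffered fluoride removes a primary TBS ether much faster than hindered secondary TBS ethers or a TBDPS ether.

**Step 12**
Reactants: 16 primary alcohol
Product: 17 propargyl ether of 16
Conditions: prop-2-yn-1-yl 2,2,2-trichloroacetimidate (1.5 equiv), TfOH (5 mol %), CH2Cl2/cyclohexane, 0 °C
Reagents that add atoms: prop-2-yn-1-yl 2,2,2-trichloroacetimidate, C#CCOC(=N)C(Cl)(Cl)Cl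
Why: acid-catalysed imidate etherification avoids an alkoxide, so the neighbouring secondary TBS group cannot migrate to the primary oxygen.

**Step 13**
Reactants: 17 propargyl ether
Product: 19 tetracyclic enone: cyclopentenone cis-fused to the seven-membered ring with a dihydropyran bridging the enone β-carbon and the quaternary carbon, via dicobalt hexacarbonyl alkyne complex 18 (not isolated)
Conditions: Co2(CO)8 (1.1 equiv), CH2Cl2, rt; then NMO (8 equiv), 0 °C to rt
Reagents that add atoms: dicobalt octacarbonyl (source of CO), O=C=[Co](=C=O)(=C=O)(=C=O)[Co](=C=O)(=C=O)(=C=O)=C=O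
Why: in the intramolecular Pauson–Khand reaction the tether forces suprafacial addition to the ring alkene on the face of the CH2O arm, so both new CH centres are set cis to that arm, and it places the carbonyl on the alkene carbon remote from the tether.

**Step 14**
Reactants: 19 tetracyclic enone
Product: 20 cis-fused hydroazulenone: 3-methylenecyclopentanone fused to the cycloheptane, CH2OH on the neighbouring quaternary carbon
Conditions: SmI2 (2.5 equiv), THF/MeOH (20:1), −78 °C, quench at −78 °C
Reagents that add atoms: none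
Why: two-electron reduction of the γ-alkoxy enone expels the allylic alkoxide (vinylogous β-elimination) and kinetic α-protonation of the dienolate leaves the exocyclic alkene, which frees the future enone methyl carbon and the primary alcohol in one step.

**Step 15**
Reactants: 20 hydroxy ketone
Product: 21 keto aldehyde (CHO on the quaternary carbon)
Conditions: DMP, CH2Cl2, 0 °C to rt
Reagents that add atoms: none
Why: Dess–Martin oxidation of the neopentyl alcohol gives a non-enolisable aldehyde under neutral conditions.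

**Step 16**
Reactants: 21 keto aldehyde
Product: 22 aldehyde N-tosylhydrazone
Conditions: TsNHNH2 (1.05 equiv), THF, rt
Reagents that add atoms: 4-methylbenzenesulfonohydrazide, Cc1ccc(cc1)S(=O)(=O)NN
Why: hydrazone condensation is much faster at the aldehyde than at the ring ketone.

**Step 17**
Reactants: 22 tosylhydrazone
Product: 25 silyl-protected tricyclic enone (full carbon skeleton of the target), via diazoalkane 23 (not isolated), via exocyclic alkene ketone 24 (not isolated)
Conditions: NaH (1.05 equiv), THF, 0 °C; then 1,4-dioxane, BnEt3NCl (10 mol %), 80 °C; then DBU (0.3 equiv), rt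
Reagents that add atoms: none
Why: Proposed new method: NaH deprotonates the tosylhydrazone and warming expels sulfinate (Bamford–Stevens) to give the neopentyl-type diazoalkane 23, whose carbon adds to the ring ketone from the only face it can reach to give a bicyclo[2.2.1] β-oxido diazonium, after which loss of N2 with 1,2-shift of the ring-fusion carbon (semipinacol, Tiffeneau–Demjanov type) gives 24 and DBU moves the exocyclic alkene into conjugation. The closest known reaction type is the intramolecular diazoalkane–ketone ring enlargement that gives bridged bicyclic ketones (and the homologation of cycloalkanones with non-stabilised diazoalkanes); what has not been shown is migration of the one-carbon bridge of the betaine, which here turns a fused cyclopentanone into a bicyclo[3.1.1]heptanone. The bond from the diazo carbon to the carbonyl carbon closes the six-membered enone ring by nucleophilic addition through a five-membered transition state, and the bond from the diazo carbon to the ring-fusion carbon closes the cyclobutane by anti-periplanar 1,2-migration with retention at the migrating carbon. The one new stereocentre, the cyclobutane CH beside the ketone, is fixed by the cis ring fusion and by the formyl-derived carbon lying on the same face as the five-membered ring, both set in steps 4 and 13. The step needs migration of the ring-fusion CH and not of the α-CH2 (which would give a bicyclo[2.2.1] isomer); this should be secured because the quaternary C(CH3)(CH2OSi) carbon on the one-carbon bridge and the silyloxy-bearing carbon crowd the exo position, so the diazonium group sits endo, where only the bond to the ring-fusion carbon is anti-periplanar to it. Carbene side reactions should be limited because the diazo carbon has no α-hydrogen and the ketone, unconjugated at this stage, is held in a 1,5-relationship.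

**Step 18**
Reactants: 25 silyl-protected tricyclic enone
Product: 26 tricyclic enone triol
Conditions: HF·pyridine (excess), THF, 0 to 40 °C
Reagents that add atoms: none
Why: fluoride-mediated desilylation removes both TBS ethers and the TBDPS ether without touching the enone or the cyclobutane.

**Step 19**
Reactants: 26 triol
Product: 27 target triangelate (CNP0266467.1)
Conditions: angelic acid (4.5 equiv), 2,4,6-trichlorobenzoyl chloride (4.5 equiv), Et3N, toluene, rt; then 26, toluene, 75 °C
Reagents that add atoms: angelic acid, C/C=C(/C)C(=O)O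
Why: Yamaguchi esterification through the preformed mixed anhydride, run without a nucleophilic catalyst, should acylate the primary and both hindered secondary hydroxyls while keeping the Z geometry of the angelates.

**Compound list**
1 | prop-2-yn-1-ol | C#CCO | starting material
2 | bromomagnesium (Z)-3-(bromomagnesio)-2-methylprop-2-en-1-olate | Br[Mg]/C=C(/C)CO[Mg]Br | intermediate
3 | (Z)-3-iodo-2-methylprop-2-en-1-ol | OC/C(C)=C\I | intermediate
4 | tert-butyl{[(Z)-3-iodo-2-methylprop-2-en-1-yl]oxy}diphenylsilane | CC(C)(C)[Si](OC/C(C)=C\I)(c1ccccc1)c1ccccc1 | intermediate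
5 | (Z)-alkenyllithium from 4 | CC(C)(C)[Si](OC/C(C)=C\[Li])(c1ccccc1)c1ccccc1 | intermediate
6 | (Z)-allylboronate, tert-butyl{[(Z)-2-methyl-4-(Bpin)but-2-en-1-yl]oxy}diphenylsilane | CC(C)(C)[Si](OC/C(C)=C\CB1OC(C)(C)C(C)(C)O1)(c1ccccc1)c1ccccc1 | intermediate
7 | 3-[(4-methoxybenzyl)oxy]propan-1-ol | COc1ccc(COCCCO)cc1 | starting material
8 | 2-methyl-2-vinyloxirane (racemic) | CC1(C=C)CO1 | starting material
9 | (2R,3R)-5-[(4-methoxybenzyl)oxy]-2-methyl-2-vinylpentane-1,3-diol | COc1ccc(COCC[C@@H](O)[C@](C)(C=C)CO)cc1 | intermediate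
10 | bis-TBS ether of 9 | COc1ccc(COCC[C@@H](O[Si](C)(C)C(C)(C)C)[C@](C)(C=C)CO[Si](C)(C)C(C)(C)C)cc1 | intermediate
11 | (3R,4R)-3-(TBS-oxy)-4-(TBS-oxymethyl)-4-methylhex-5-en-1-ol | OCC[C@@H](O[Si](C)(C)C(C)(C)C)[C@](C)(C=C)CO[Si](C)(C)C(C)(C)C | intermediate
12 | (3R,4R)-3-(TBS-oxy)-4-(TBS-oxymethyl)-4-methylhex-5-enal | O=CC[C@@H](O[Si](C)(C)C(C)(C)C)[C@](C)(C=C)CO[Si](C)(C)C(C)(C)C | intermediate
13 | (3S,4R,6R,7R)-6-(TBS-oxy)-7-(TBS-oxymethyl)-3-(TBDPS-oxymethyl)-3,7-dimethylnona-1,8-dien-4-ol | CC(C)(C)[Si](OC[C@](C)(C=C)[C@H](O)C[C@@H](O[Si](C)(C)C(C)(C)C)[C@](C)(C=C)CO[Si](C)(C)C(C)(C)C)(c1ccccc1)c1ccccc1 | intermediate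
14 | TBS ether of 13 | CC(C)(C)[Si](OC[C@](C)(C=C)[C@H](O[Si](C)(C)C(C)(C)C)C[C@@H](O[Si](C)(C)C(C)(C)C)[C@](C)(C=C)CO[Si](C)(C)C(C)(C)C)(c1ccccc1)c1ccccc1 | intermediate
15 | cycloheptene with 3-CH2OTBS, 4-OTBS, 6-OTBS, 7-CH2OTBDPS and 3,7-dimethyl groups | CC(C)(C)[Si](OC[C@]1(C)C=C[C@](C)(CO[Si](C)(C)C(C)(C)C)[C@H](O[Si](C)(C)C(C)(C)C)C[C@H]1O[Si](C)(C)C(C)(C)C)(c1ccccc1)c1ccccc1 | intermediate
16 | primary alcohol from 15 | CC(C)(C)[Si](OC[C@]1(C)C=C[C@](C)(CO)[C@H](O[Si](C)(C)C(C)(C)C)C[C@H]1O[Si](C)(C)C(C)(C)C)(c1ccccc1)c1ccccc1 | intermediate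
17 | propargyl ether of 16 | CC(C)(C)[Si](OC[C@]1(C)C=C[C@](C)(COCC#C)[C@H](O[Si](C)(C)C(C)(C)C)C[C@H]1O[Si](C)(C)C(C)(C)C)(c1ccccc1)c1ccccc1 | intermediate
18 | dicobalt hexacarbonyl complex of alkyne 17 | CC(C)(C)[Si](OC[C@]1(C)C=C[C@](C)(COCC23[Co]4(=C=O)(=C=O)(=C=O)[Co]2(=C=O)(=C=O)(=C=O)[CH]34)[C@H](O[Si](C)(C)C(C)(C)C)C[C@H]1O[Si](C)(C)C(C)(C)C)(c1ccccc1)c1ccccc1 | intermediate
19 | tetracyclic Pauson–Khand enone (cis-fused cyclopentenone, bridging dihydropyran) | CC(C)(C)[Si](OC[C@]1(C)[C@@H]2C(=O)C=C3COC[C@]([C@H]23)(C)[C@H](O[Si](C)(C)C(C)(C)C)C[C@H]1O[Si](C)(C)C(C)(C)C)(c1ccccc1)c1ccccc1 | intermediate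
20 | cis-fused 3-methylenecyclopentanone–cycloheptane with CH2OH on the quaternary carbon | CC(C)(C)[Si](OC[C@]1(C)[C@@H]2C(=O)CC(=C)[C@@H]2[C@](C)(CO)[C@H](O[Si](C)(C)C(C)(C)C)C[C@H]1O[Si](C)(C)C(C)(C)C)(c1ccccc1)c1ccccc1 | intermediate
21 | keto aldehyde from 20 | CC(C)(C)[Si](OC[C@]1(C)[C@@H]2C(=O)CC(=C)[C@@H]2[C@](C)(C=O)[C@H](O[Si](C)(C)C(C)(C)C)C[C@H]1O[Si](C)(C)C(C)(C)C)(c1ccccc1)c1ccccc1 | intermediate
22 | (E)-N-tosylhydrazone of 21 | CC(C)(C)[Si](OC[C@]1(C)[C@@H]2C(=O)CC(=C)[C@@H]2[C@](C)(/C=N/NS(=O)(=O)c2ccc(C)cc2)[C@H](O[Si](C)(C)C(C)(C)C)C[C@H]1O[Si](C)(C)C(C)(C)C)(c1ccccc1)c1ccccc1 | intermediate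
23 | diazoalkane from 22 | CC(C)(C)[Si](OC[C@]1(C)[C@@H]2C(=O)CC(=C)[C@@H]2[C@](C)(C=[N+]=[N-])[C@H](O[Si](C)(C)C(C)(C)C)C[C@H]1O[Si](C)(C)C(C)(C)C)(c1ccccc1)c1ccccc1 | intermediate
24 | ring-enlarged tricyclic ketone with exocyclic methylene | CC(C)(C)[Si](OC[C@]1(C)[C@@H]2[C@H]3C(=O)CC(=C)[C@@H]2[C@@]3(C)[C@H](O[Si](C)(C)C(C)(C)C)C[C@H]1O[Si](C)(C)C(C)(C)C)(c1ccccc1)c1ccccc1 | intermediate
25 | silyl-protected tricyclic enone | CC(C)(C)[Si](OC[C@]1(C)[C@@H]2[C@H]3C(=O)C=C(C)[C@@H]2[C@@]3(C)[C@H](O[Si](C)(C)C(C)(C)C)C[C@H]1O[Si](C)(C)C(C)(C)C)(c1ccccc1)c1ccccc1 | intermediate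
26 | tricyclic enone triol | OC[C@]1(C)[C@@H]2[C@H]3C(=O)C=C(C)[C@@H]2[C@@]3(C)[C@H](O)C[C@H]1O | intermediate
27 | CNP0266467.1, tris[(Z)-2-methylbut-2-enoate] of 26 | C/C=C(/C)C(=O)OC[C@]1(C)[C@@H]2[C@H]3C(=O)C=C(C)[C@@H]2[C@@]3(C)[C@H](OC(=O)/C(C)=C\C)C[C@H]1OC(=O)/C(C)=C\C | target

**Step count**
Total steps: 19. Longest linear sequence: 16 steps (7 to 27, steps 4–19); the boronate branch (steps 1–3) joins at step 8.

**Steps most likely to fail, with fallbacks**

Step 17 (Proposed new method). The 1,2-shift may lose its regiocontrol (migration of the α-CH2 after exo placement of the diazonium group), or the diazoalkane may decompose by carbene-type pathways before it adds to the ketone. The fallback separates carbonyl addition from migration and uses known reactions. It sets out from keto aldehyde 21: hydrazine hydrate (1 equiv, 0 °C) gives the aldehyde hydrazone F1, and I2/Et3N converts this into the gem-diiodide F2 (no α-hydrogen, so no vinyl iodide forms). SmI2 in THF then generates the α-iodoalkylsamarium, which adds to the ring ketone to give the bridgehead iodohydrin F3, whose endo-iodo epimer is separated. AgBF4 triggers the halohydrin ring enlargement to ketone 24, and DBU isomerisation brings the route back at 25.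

Step 13. The cobalt–alkyne complex may fail to insert the ring alkene, which is flanked by two quaternary carbons, and decomplex or reduce instead. The fallback replaces the cobalt carbonyl chemistry by an early-metal oxidative cyclisation on a silyl-capped alkyne. It sets out from alcohol 16: 3-(trimethylsilyl)prop-2-yn-1-yl trichloroacetimidate/TfOH gives the silylalkyne ether F4. Cp2ZrCl2 with n-BuLi (2 equiv) then couples alkyne and ring alkene to the zirconacyclopentene F5, and CO (1 atm) converts this into the 2-silyl enone F6. Protodesilylation with TsOH·H2O (cat.) returns the route at 19.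

Step 10. Ring closure may stall because both vinyl groups sit on quaternary carbons, leaving oligomers or unreacted diene. The fallback forms the same alkene by carbonyl coupling. It sets out from diene 14: ozonolysis (O3, CH2Cl2, −78 °C; PPh3) gives the dialdehyde F7, and McMurry coupling (TiCl3, Zn–Cu, DME, reflux, high dilution) closes the cycloheptene, returning at 15.

**Further compounds**
F1 | step 17 | hydrazone of keto aldehyde 21 | CC(C)(C)[Si](OC[C@]1(C)[C@@H]2C(=O)CC(=C)[C@@H]2[C@](C)(C=NN)[C@H](O[Si](C)(C)C(C)(C)C)C[C@H]1O[Si](C)(C)C(C)(C)C)(c1ccccc1)c1ccccc1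
F2 | step 17 | gem-diiodide from F1 | CC(C)(C)[Si](OC[C@]1(C)[C@@H]2C(=O)CC(=C)[C@@H]2[C@](C)(C(I)I)[C@H](O[Si](C)(C)C(C)(C)C)C[C@H]1O[Si](C)(C)C(C)(C)C)(c1ccccc1)c1ccccc1
F3 | step 17 | bridgehead iodohydrin (endo-iodo) | CC(C)(C)[Si](OC[C@]1(C)[C@@H]2[C@@]3(O)CC(=C)[C@@H]2[C@](C)([C@@H]3I)[C@H](O[Si](C)(C)C(C)(C)C)C[C@H]1O[Si](C)(C)C(C)(C)C)(c1ccccc1)c1ccccc1
F4 | step 13 | 3-(trimethylsilyl)propargyl ether of 16 | CC(C)(C)[Si](OC[C@]1(C)C=C[C@](C)(COCC#C[Si](C)(C)C)[C@H](O[Si](C)(C)C(C)(C)C)C[C@H]1O[Si](C)(C)C(C)(C)C)(c1ccccc1)c1ccccc1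
F5 | step 13 | zirconacyclopentene | CC(C)(C)[Si](OC[C@]1(C)[C@@H]2[Zr](C3C=CC=C3)(C3C=CC=C3)C([Si](C)(C)C)=C3COC[C@]([C@H]23)(C)[C@H](O[Si](C)(C)C(C)(C)C)C[C@H]1O[Si](C)(C)C(C)(C)C)(c1ccccc1)c1ccccc1
F6 | step 13 | 2-(trimethylsilyl) enone | CC(C)(C)[Si](OC[C@]1(C)[C@@H]2C(=O)C([Si](C)(C)C)=C3COC[C@]([C@H]23)(C)[C@H](O[Si](C)(C)C(C)(C)C)C[C@H]1O[Si](C)(C)C(C)(C)C)(c1ccccc1)c1ccccc1
F7 | step 10 | dialdehyde from diene 14 | CC(C)(C)[Si](OC[C@](C)(C=O)[C@H](O[Si](C)(C)C(C)(C)C)C[C@@H](O[Si](C)(C)C(C)(C)C)[C@](C)(C=O)CO[Si](C)(C)C(C)(C)C)(c1ccccc1)c1ccccc1
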